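**Plan** (terpenoid numbering C1–C10 for each decalin half; the CH2CH2 linker sits on C9)

1. Last cut: the exocyclic methylene is taken back to one carbonyl of a C2-symmetric 8,14-diketone, so both halves are built as one.
2. Key cut, made in both halves at once: the ring-A bond between the carbinol carbon C3 and the gem-dimethyl carbon C4. The enabling feature is that C4 hangs on ring-fusion carbon C5 and C3 ends the arm C1–C2–C3 on ring-fusion carbon C10, so a tertiary C4 radical (from an isopropenyl group) and a C3 aldehyde are 1,6-related across the C5–C10 bond of an intact ring B and close ring A 6-exo.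
3. Next cut: the central CH2–CH2 bond, by tail-to-tail reductive dimerisation of an α-methylene ketone.
4. Ring B, with C8=O, the C10 methyl, C5 and C4 with both its methyls, is bought as (+)-verbenone. Its cyclobutane is a temporary ring: it allows enolisation towards C9 only, steers the cuprate, and on strain-driven opening unveils the isopropenyl group.
5. Forward order: verbenone → C10 quaternary centre → C9 methylene → dimer → cyclobutane opening → dialdehyde → both A rings in one radical event → mono-methylenation.
6. Stereochemistry: C5 is bought; C10 is relayed from it (conjugate addition anti to the gem-dimethyl bridge); C9 comes from enolate protonation and equilibration; C3 from the chair of the radical cyclisation.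

Key step: step 7

Remark: (1R,5R)-(+)-verbenone is taken as a commercial chiral-pool material. The two carbonyl groups of the C2-symmetric diketone that precedes the target are homotopic, so the last step is a statistical mono-olefination that can give only one constitution.

**Step 1**
Reactants: 1 (1R,5R)-(+)-verbenone; 2 3-chloropropan-1-ol
Product: 4 (1R,4R,5R)-4-(3-hydroxypropyl)-4,6,6-trimethylbicyclo[3.1.1]heptan-2-one, via alkoxide Grignard reagent 3 (not isolated)
Conditions: 2, MeMgCl (1 equiv), THF, −20 °C, then Mg, reflux (gives 3, used in excess); CuBr·SMe2 (20 mol %), then 1, THF, −40 → 0 °C; aq. NH4Cl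
Reagents that add atoms: none
Why: Copper-catalysed conjugate addition of a Grignard reagent (hydroxyl masked as its magnesium alkoxide) to the β,β-disubstituted enone should deliver the chain to C4 from the face of the CH2 bridge, away from the gem-dimethyl bridge, which sets the quaternary centre (later C10) with the chain trans and the methyl cis to the gem-dimethyl carbon on the neighbouring bridgehead.

**Step 2**
Reactants: 4
Product: 7 (1R,4S,5S)-4-(3-hydroxypropyl)-4,6,6-trimethyl-3-methylidenebicyclo[3.1.1]heptan-2-one, via Mannich base 5 (not isolated), via methiodide 6 (not isolated)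
Conditions: LDA (2.2 equiv), THF, −78 °C; CH2=NMe2+ I−, −78 °C → rt; aq. work-up; MeI, CH2Cl2, rt; aq. NaHCO3, CH2Cl2, rt
Reagents that add atoms: Eschenmoser's salt (N,N-dimethylmethyleneiminium iodide), C=[N+](C)C.[I-]
Why: Because C1 is a bridgehead the ketone can enolise only towards C3, so enolate formation, Mannich reaction, N-methylation and Hofmann-type (E1cB) elimination should give the α-methylene ketone regiospecifically (Eschenmoser methylenation); the transient C3 centre of 5 and 6 is destroyed.

**Step 3**
Reactants: 7 (two molecules)
Product: 8 1,2-bis[(1R,3R,4S,5S)-4-(3-hydroxypropyl)-4,6,6-trimethyl-2-oxobicyclo[3.1.1]heptan-3-yl]ethane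
Conditions: SmI2 (1.1 equiv per enone), THF–HMPA, −78 → 0 °C; aq. NH4Cl
Reagents that add atoms: none
Why: SmI2 reduces the enone to its radical anion, which couples tail-to-tail at the unhindered exocyclic CH2 (reductive hydrodimerisation of an enone to a 1,6-diketone), and protonation of the bis-enolate from the face of the CH2 bridge should place the new CH2–CH2 link syn to the gem-dimethyl bridge, cis to the C4 methyl as C9 requires (an epimer formed here would be corrected in step 5).

**Step 4**
Reactants: 8
Product: 9 1,2-bis[(1R,5S,6S)-2-acetoxy-6-(3-acetoxypropyl)-6-methyl-5-(prop-1-en-2-yl)cyclohex-2-en-1-yl]ethane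
Conditions: BF3·OEt2, Zn(OAc)2, Ac2O, 0 °C → rt
Reagents that add atoms: acetic anhydride, CC(=O)OC(C)=O
Why: Lewis-acid-mediated cyclobutane fragmentation of a nopinone-type ketone: heterolysis of the strained bond between the α-bridgehead carbon and the gem-dimethyl carbon gives an enolate, trapped as the enol acetate on the side away from C9, and a tertiary cation that loses a methyl proton to give the isopropenyl group, while the primary hydroxyls are acetylated and no stereocentre is touched.

**Step 5**
Reactants: 9
Product: 10 1,2-bis[(1R,2S,3S)-2-(3-hydroxypropyl)-2-methyl-6-oxo-3-(prop-1-en-2-yl)cyclohexyl]ethane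
Conditions: K2CO3, MeOH, rt
Reagents that add atoms: none
Why: Base-mediated transesterification frees both ketones and both primary alcohols, and under these conditions the α-centre C9 should settle in the configuration drawn, in which the linker, the isopropenyl group and the three-carbon arm are all equatorial.

**Step 6**
Reactants: 10
Product: 11 1,2-bis[(1R,2S,3S)-2-methyl-6-oxo-2-(3-oxopropyl)-3-(prop-1-en-2-yl)cyclohexyl]ethane
Conditions: Dess–Martin periodinane, pyridine, CH2Cl2, 0 °C → rt; used directly
Reagents that add atoms: none
Why: Dess–Martin oxidation of the primary alcohols under buffered, non-enolising conditions should give the dialdehyde without touching the ketones, the isopropenyl groups or the α-centres.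

**Step 7**
Reactants: 11
Product: 12 26,27-dinor-8,14-dioxo-α-onocerin (C2-symmetric diketone diol: two 3β-hydroxy-4,4,10-trimethyl-8-oxo-trans-decalin units joined at C9 by CH2CH2)
Conditions: Fe(acac)3, PhSiH3, EtOH (degassed), 60 °C
Reagents that add atoms: none
Why: Fe(acac)3 and PhSiH3 in ethanol generate an iron hydride that transfers a hydrogen atom to the CH2 terminus of each isopropenyl group (Markovnikov MHAT); the tertiary radical so formed at the gem-dimethyl carbon C4 adds to the aldehyde carbon C3 of the three-carbon arm on C10, and the alkoxy radical is reduced and protonated in the medium to the secondary alcohol. The closest known reaction type is the iron-mediated, HAT-initiated reductive radical cyclisation of alkene-tethered ketones and aldehydes. Each ring A closes in the 6-exo-trig mode onto the C=O group through a chair transition state. The trans ring fusion is not created here but dictated by the existing C5 and C10 centres, whose two tethers are trans-diequatorial on ring B; the new carbinol centre C3 is controlled by that chair, in which the carbonyl oxygen lies pseudo-equatorial, and because radical addition to C=O is reversible the more stable equatorial alkoxy radical should be funnelled to the 3β-alcohol. The step needs chemoselectivity for the aldehyde over the C8 ketone, secured because attack on C8 would be a strained bridging 5-exo closure whereas attack on C3 is an unstrained chair 6-exo closure onto the better acceptor, and it needs the isopropenyl groups to be the only alkenes present, which is why the exocyclic methylene of the target is introduced only in step 8.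

**Step 8**
Reactants: 12
Product: 13 26-nor-8-oxo-α-onocerin
Conditions: Ph3PCH3Br (1.1 equiv), KOtBu (3.2 equiv), THF–toluene, rt → 60 °C; aq. NH4Cl
Reagents that add atoms: methyltriphenylphosphonium bromide, C[P+](c1ccccc1)(c1ccccc1)c1ccccc1.[Br-]
Why: Wittig methylenation with a limiting amount of ylide (the excess base only holds the two hydroxyls as alkoxides) should convert one of the two homotopic ketones, so that only 13 can form as mono-olefin (unreacted 12 and the bis-olefin are separable and 12 is recycled), and the α-centre of the remaining ketone stays in its preferred equatorial configuration.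

**Compound list**

1 | (1R,5R)-(+)-verbenone | CC1=CC(=O)[C@@H]2C[C@H]1C2(C)C | starting material
2 | 3-chloropropan-1-ol | OCCCCl | starting material
3 | 3-(chloromagnesiooxy)propylmagnesium chloride (alkoxide Grignard reagent) | Cl[Mg]CCCO[Mg]Cl | intermediate
4 | (1R,4R,5R)-4-(3-hydroxypropyl)-4,6,6-trimethylbicyclo[3.1.1]heptan-2-one (chain anti to the gem-dimethyl bridge) | C[C@@]1(CCCO)CC(=O)[C@@H]2C[C@H]1C2(C)C | intermediate
5 | Mannich base, 3-(dimethylaminomethyl) derivative of 4 (CH2NMe2 anti to the gem-dimethyl bridge) | C[C@@]1(CCCO)[C@H](CN(C)C)C(=O)[C@@H]2C[C@H]1C2(C)C | intermediate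
6 | methiodide of 5 | C[C@@]1(CCCO)[C@H](C[N+](C)(C)C)C(=O)[C@@H]2C[C@H]1C2(C)C.[I-] | intermediate
7 | (1R,4S,5S)-4-(3-hydroxypropyl)-4,6,6-trimethyl-3-methylidenebicyclo[3.1.1]heptan-2-one | C[C@@]1(CCCO)C(=C)C(=O)[C@@H]2C[C@H]1C2(C)C | intermediate
8 | 1,2-bis[(1R,3R,4S,5S)-4-(3-hydroxypropyl)-4,6,6-trimethyl-2-oxobicyclo[3.1.1]heptan-3-yl]ethane (linker syn to the gem-dimethyl bridge) | C[C@@]1(CCCO)[C@@H](CC[C@H]3C(=O)[C@@H]4C[C@@H](C4(C)C)[C@]3(C)CCCO)C(=O)[C@@H]2C[C@H]1C2(C)C | intermediate
9 | 1,2-bis[(1R,5S,6S)-2-acetoxy-6-(3-acetoxypropyl)-6-methyl-5-(prop-1-en-2-yl)cyclohex-2-en-1-yl]ethane | C[C@@]1(CCCOC(C)=O)[C@@H](CC[C@H]3C(OC(C)=O)=CC[C@@H](C(C)=C)[C@]3(C)CCCOC(C)=O)C(OC(C)=O)=CC[C@H]1C(C)=C | intermediate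
10 | 1,2-bis[(1R,2S,3S)-2-(3-hydroxypropyl)-2-methyl-6-oxo-3-(prop-1-en-2-yl)cyclohexyl]ethane | C[C@@]1(CCCO)[C@@H](CC[C@H]3C(=O)CC[C@@H](C(C)=C)[C@]3(C)CCCO)C(=O)CC[C@H]1C(C)=C | intermediate
11 | 1,2-bis[(1R,2S,3S)-2-methyl-6-oxo-2-(3-oxopropyl)-3-(prop-1-en-2-yl)cyclohexyl]ethane | C[C@@]1(CCC=O)[C@@H](CC[C@H]3C(=O)CC[C@@H](C(C)=C)[C@]3(C)CCC=O)C(=O)CC[C@H]1C(C)=C | intermediate
12 | 26,27-dinor-8,14-dioxo-α-onocerin | O=C1CC[C@H]2C(C)(C)[C@@H](O)CC[C@]2(C)[C@H]1CC[C@H]1C(=O)CC[C@H]2C(C)(C)[C@@H](O)CC[C@]12C | intermediate
13 | 26-nor-8-oxo-α-onocerin | C=C1CC[C@H]2C(C)(C)[C@@H](O)CC[C@]2(C)[C@H]1CC[C@H]1C(=O)CC[C@H]2C(C)(C)[C@@H](O)CC[C@]12C | target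

**Totals**

Total step count: 8. Longest linear sequence: 8 steps (from 1).

**Steps most likely to fail**

Step 7. The aldehydes may be reduced or acetalised by the silane–ethanol medium before the radical arrives. The tertiary radical may be reduced instead of cyclising (net hydrogenation of the isopropenyl group). The iron salt may promote an intramolecular aldol between C9 and the aldehyde. Facial control at the carbinol carbon may be incomplete. The fallback sets out from 11: Markovnikov addition of dry HBr (CH2Cl2, −78 °C) to both isopropenyl groups should give the bis(tertiary bromide) dialdehyde F1. Slow addition of Bu3SnH with AIBN in benzene at 80 °C then generates the same two tertiary radicals by bromine abstraction in a medium that does not reduce aldehydes. 6-exo addition to each CHO followed by hydrogen transfer from the tin hydride to the alkoxy radical comes back to the route at 12.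

Step 8. The two equivalent carbonyl groups cannot be told apart, so over-olefination competes. The basic ylide may enolise the hindered ketone instead of adding to it, and base may epimerise the centre next to the remaining ketone. The fallback sets out from 12: exhaustive methylenation with an excess of a non-basic titanium methylidene reagent (Zn, CH2Br2, TiCl4; Takai–Lombardo methylenation) should give α-onocerin F2. One of its two equivalent exocyclic alkenes is then cleaved with a limiting amount of oxidant (cat. OsO4, NaIO4, 2,6-lutidine, aqueous dioxane; Lemieux–Johnson cleavage), which comes back to the route at 13. The ketone is thus unveiled without base, and over-cleavage only returns 12.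

Step 3. The enone radical anion may be protonated and reduced further to the saturated α-methyl ketone before it couples, and the ketyl-type radical anion may open the adjacent cyclobutane. The fallback sets out from 7: conjugate addition of benzeneselenol (PhSeSePh, NaBH4, EtOH, then AcOH) to one portion of 7 should give the β-phenylselanyl ketone F3. Bu3SnH and AIBN in benzene, in the presence of a second portion of 7, then generate a neutral primary radical that adds to the exocyclic CH2 of 7 (Giese addition). The resulting α-keto radical takes hydrogen from the tin hydride on the face away from the gem-dimethyl bridge, which comes back to the route at 8.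

**Further compounds**

F1 | step 7 | bis(tertiary bromide) of 11 (each isopropenyl replaced by 2-bromopropan-2-yl, configurations as in 11) | C[C@@]1(CCC=O)[C@@H](CC[C@H]3C(=O)CC[C@@H](C(C)(C)Br)[C@]3(C)CCC=O)C(=O)CC[C@H]1C(C)(C)Br
F2 | step 8 | α-onocerin | C=C1CC[C@H]2C(C)(C)[C@@H](O)CC[C@]2(C)[C@H]1CC[C@H]1C(=C)CC[C@H]2C(C)(C)[C@@H](O)CC[C@]12C
F3 | step 3 | 4-(3-hydroxypropyl)-4,6,6-trimethyl-3-[(phenylselanyl)methyl]bicyclo[3.1.1]heptan-2-one (CH2SePh syn to the gem-dimethyl bridge, other centres as in 7) | C[C@@]1(CCCO)[C@@H](C[Se]c2ccccc2)C(=O)[C@@H]2C[C@H]1C2(C)C
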